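# Synthesis plan for the macrocyclic diaryl ether CNP0393720.0 (compound 30)

## The problem

Target 30 is a 21-membered oxa-cyclophane in which ring A and ring B are joined twice: through a diaryl ether oxygen and through an unbranched chain of fourteen methylene groups. Ring A is a 1,3,5-trisubstituted benzene with a free hydroxyl at C1, the ether oxygen at C3 and the chain at C5. Ring B is a hydroquinone (hydroxyls at C2 and C5) with the aryloxy group at C1 and the chain at C3, so its C2 hydroxyl is flanked on both sides. There is no stereocentre and no double bond outside the arenes, so nothing needs stereocontrol. The problems are regiochemical: which of the two meta oxygens of ring A is arylated, where the three substituents sit on ring B, and how a 21-membered ring is closed without oligomers. The obvious ring A precursor, a 5-alkylresorcinol, has two equivalent hydroxyls, so any ether-forming route has to desymmetrise it. The free 2-aryloxy-6-alkylhydroquinone is oxidised to the quinone by air and base and should be unmasked last. Several intermediates are also fragile: a terminal aryl ethynyl ether towards water and acid, a 3-alkylcyclobutenone towards base, and an allylarene towards double-bond migration. The enabling feature is the mutual meta arrangement of OH, OAr and CH2 on ring A. This is the pattern formed when the four carbons of a 3-alkylcyclobutenone are expanded by the two carbons of an oxygen-substituted alkyne: C1 (OH) comes from the ketone carbonyl and C3 (OAr) from the alkyne, so the two oxygens are different from the outset.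

## Retrosynthesis

**30 back to 29.** The two O–CH3 bonds on ring B are cut. Methyl ethers are chosen because they survive every earlier condition: butyllithium at low temperature, the Claisen rearrangement near 190 °C, the benzannulation at 110 °C, ruthenium carbenes and hydrogenation. The forward step must cleave both ethers, including the flanked one at C2, while leaving the diaryl ether intact. A diaryl ether offers no sp3 carbon for bromide attack, so it should survive.

**29 back to 28 and 27.** The chain is cut between its second and third carbon counted from ring B, as an alkene (28) formed by ring-closing metathesis of diene 27. This position leaves a three-carbon allyl group on ring B, which a Claisen rearrangement puts on exactly the right ortho carbon. The other thirteen carbons stay on the ring A precursor as a terminal alkenyl chain. Closing the macrocycle at the ether oxygen instead would require an intramolecular Ullmann reaction on a 21-membered ring. A cut further along the chain would require a homologated arm on ring B. The forward reaction needs high dilution and suppression of allyl-to-propenyl isomerisation. The alkene geometry does not matter, since hydrogenation gives 29 from either isomer.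

**27 back to 22 and 15.** Two ring A bonds are cut: C1–C2 and C3–C4, where C2 is the CH between the two oxygens. This splits 27 into 3-(tridec-12-enyl)cyclobut-2-enone 22 and aryl ethynyl ether 15. The alternative is etherification of a 5-alkylresorcinol, which needs a statistical or protecting-group desymmetrisation and an Ullmann coupling with a hindered ortho-methoxyphenol. Here the hydroxyl and the aryloxy group come from different reactants and no desymmetrisation is needed. The cut removes ring A entirely and leaves two fragments of seventeen and thirteen carbons. The forward reaction needs the ynol ether to add to the vinylketene with its oxygen-free carbon on the ketene carbonyl carbon, and it must do so faster than either partner decomposes.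

**15 back to 12, and 12 back to 9 and 10.** The O–C(sp) bond is cut. A phenol cannot be O-alkynylated directly, so trichloroethylene 10 is used as the two-carbon unit. Phenol 9 is converted to the (E)-1,2-dichlorovinyl ether 12, which is then dehalogenated with base to the alkyne. Both alkyne carbons of 15 end up as ring A carbons C2 and C3.

**9 back to 6, 5, 3, 1 and 2.** The phenolic C–O bond of 9 is traced to the C–Br bond of 6 (lithium–bromine exchange, borylation, oxidation). The methyl ether of 6 is traced to phenol 5. The allyl C–C bond of 5 is traced to allyl ether 3 by an aromatic Claisen rearrangement, and 3 comes from 2-bromo-4-methoxyphenol 1 and allyl bromide 2. In 3 the bromine blocks one ortho carbon and the methoxy group blocks the para carbon, so the allyl group can only go to the carbon required. The bromine then marks the site of the third oxygen.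

**22 back to 18 and 19, and 18 back to 16 and 17.** The bond between the chain and the four-membered ring is cut. The Grignard reagent from 13-bromotridec-1-ene 18 adds to the carbonyl of 3-ethoxycyclobut-2-enone 19, and acid hydrolysis with carbonyl transposition gives 22. Bromide 18 comes in one step from 1,10-dibromodecane 16 and allylmagnesium bromide 17 by copper-catalysed coupling. This is shorter than a two-step homologation of an eleven-carbon bromide.

Remark: 28 is carried as an E/Z mixture, because both isomers give 29 on hydrogenation.

## Roads not taken

**Alternative 1:** The cut is the bond between ring B C3 and the benzylic chain carbon. The precursor is the 19-membered macrocyclic aryl 1-alkylallyl ether A1, in which the C2 oxygen of ring B carries the secondary allylic carbon of the chain. On heating it should undergo a ring-expanding aromatic Claisen rearrangement to the 21-membered cyclophane A2, with a free C2 phenol and an (E)-alkene.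
- Merits: the step needs no metal and no reagent. C3 is the only free ortho carbon, so the regiochemistry is certain. The aromatic Claisen rearrangement is a safer reaction class than a benzannulation with an aryloxyalkyne, and in this respect the alternative is better.
- Weak points: the macrocyclisation problem is moved, not solved. A1 itself needs a 19-membered ring closure, either by etherification of a hindered ortho-aryloxyphenol with a secondary allylic electrophile (prone to allylic transposition and elimination) or by an intramolecular Ullmann reaction. Ring A must still be made from a desymmetrised resorcinol. Secondary allyl aryl ethers near 200 °C also lose the allyl unit as a diene.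
- Comparison: hydrogenation and demethylation follow in both plans. The chosen plan sets against the safer key step a ring A whose oxygens never need differentiation and a macrocyclisation by metathesis. It uses the same Claisen logic on the simple ether 3.

**Alternative 2:** The cut removes ring B and the macrocycle together. The precursor A3 is an (E)-alkenyl(methoxy)carbene Cr(CO)5 complex, linked through the fourteen-carbon chain and ring A to an aryl ethynyl ether. An intramolecular Dötz benzannulation should insert the alkyne and one CO and then electrocyclise to give macrocycle A4.
- Merits: three C–C bonds, ring B and the 21-membered ring form in one operation. The ring B oxygens come out differentiated as a 4-methoxyphenol, and no metathesis or hydrogenation is needed. In bonds formed per step this road is better than the chosen one.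
- Weak points: A3 contains two groups that react with each other on mild warming, so it must be assembled last and cold, on a substrate that already carries the sensitive ynol ether. The chromium is stoichiometric. Electron-rich alkynes are the ones that most often divert Fischer carbene complexes to cyclobutenones and 2:1 adducts. The bimolecular-type insertion must compete with decomposition at the dilution a 21-membered ring demands. The ring A part of A3 again needs a mono-etherified resorcinol.
- Comparison: the chosen plan accepts two extra steps (metathesis, hydrogenation). In return, ring formation and macrocyclisation are separate steps, each resting on a well-behaved reaction class.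

**Alternative 3:** The cut is the ring B C1–O bond of the diaryl ether. The precursor A5 is a 2-bromo-6-alkyl-1,4-benzoquinone whose chain ends in the ring A phenol. The phenoxide should add to the bromine-bearing carbon and expel bromide, closing the ring to the aryloxyquinone A6. Reduction and one demethylation would then finish the synthesis.
- Merits: ring B is used in its quinone oxidation state, so only one methyl ether remains at the end. The bromine fixes the site of attack, and the endgame is shorter than in the chosen plan.
- Weak points: a 21-membered ring would be closed by an addition–elimination on a base-sensitive bromoquinone at high dilution. The phenoxide can also add at the unsubstituted quinone carbons, with re-oxidation giving regioisomers, or react through carbon. A5 needs a mono-protected resorcinol, a fourteen-carbon linker built between two arenes, and a quinone oxidation next to a latent free phenol.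
- Comparison: the step count could be similar to the chosen plan. The chosen plan offers a macrocyclisation with predictable behaviour at high dilution and no resorcinol desymmetrisation.

Key step: step 9

## Route

Step 1
Reactants: 1 2-bromo-4-methoxyphenol; 2 allyl bromide (3-bromoprop-1-ene)
Product: 3 1-(allyloxy)-2-bromo-4-methoxybenzene
Conditions: K2CO3, acetone, reflux
Reagents that add atoms: none
Why: Williamson ether synthesis on the only acidic OH; the aryl bromide and the methyl ether are inert.

Step 2
Reactants: 3 1-(allyloxy)-2-bromo-4-methoxybenzene
Product: 5 2-allyl-6-bromo-4-methoxyphenol, via ortho-dienone 4 (not isolated)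
Conditions: N,N-diethylaniline, 190 °C, argon
Reagents that add atoms: none
Why: Aromatic Claisen rearrangement; the [3,3] shift can end productively only at the free ortho carbon, because the other ortho carbon carries bromine and the para carbon carries methoxy, and dienone 4 enolises to the phenol.

Step 3
Reactants: 5 2-allyl-6-bromo-4-methoxyphenol
Product: 6 1-allyl-3-bromo-2,5-dimethoxybenzene
Conditions: MeI, K2CO3, DMF, rt to 40 °C
Reagents that add atoms: iodomethane, CI
Why: Williamson methylation; the small electrophile reaches the 2,6-disubstituted phenoxide without difficulty.

Step 4
Reactants: 6 1-allyl-3-bromo-2,5-dimethoxybenzene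
Product: 9 3-allyl-2,5-dimethoxyphenol, via aryllithium 7 (not isolated), via dimethyl arylboronate 8 (not isolated)
Conditions: n-BuLi, THF, −78 °C; B(OMe)3, −78 °C to rt; then 30% H2O2, aq NaOH, 0 °C to rt
Reagents that add atoms: hydrogen peroxide, OO
Why: Lithium–bromine exchange at −78 °C is faster than deprotonation of the allylic CH2; borylation and oxidative 1,2-shift of the aryl group from boron to oxygen then give the phenol, and alkaline peroxide does not attack the isolated alkene.

Step 5
Reactants: 9 3-allyl-2,5-dimethoxyphenol; 10 trichloroethylene
Product: 12 1-allyl-3-{[(E)-1,2-dichlorovinyl]oxy}-2,5-dimethoxybenzene, via dichloroacetylene 11 (not isolated)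
Conditions: K2CO3, DMF, 70 °C
Reagents that add atoms: none
Why: Greene-type synthesis of 1,2-dichlorovinyl ethers: the base eliminates HCl from 10 to give 11, and anti addition of the phenoxide and a proton across the triple bond gives the E ether.

Step 6
Reactants: 12 1-allyl-3-{[(E)-1,2-dichlorovinyl]oxy}-2,5-dimethoxybenzene
Product: 15 3-allyl-2,5-dimethoxyphenyl ethynyl ether, via chloroethynyl ether 13 (not isolated), via lithium acetylide 14 (not isolated)
Conditions: n-BuLi (2.4 equiv), Et2O, −78 to −40 °C; H2O, −78 to 0 °C; extracted into toluene, dried and used at once as a solution
Reagents that add atoms: none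
Why: Greene ynol ether synthesis: deprotonation and β-elimination of LiCl give 13, lithium–chlorine exchange gives 14, and protonation gives the terminal ynol ether; the aryl ether has no β-hydrogen and so cannot fragment by a retro-ene reaction.

Step 7
Reactants: 16 1,10-dibromodecane; 17 allylmagnesium bromide
Product: 18 13-bromotridec-1-ene
Conditions: Li2CuCl4 (3 mol %), THF, 0 °C to rt; 16 in threefold excess, recovered by distillation
Reagents that add atoms: none
Why: Kochi-type copper-catalysed coupling of a Grignard reagent with a primary alkyl bromide; the excess of 16 holds back the second allylation, and the three components differ enough in boiling point to be separated by distillation.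

Step 8
Reactants: 18 13-bromotridec-1-ene; 19 3-ethoxycyclobut-2-enone
Product: 22 3-(tridec-12-en-1-yl)cyclobut-2-en-1-one, via Grignard reagent 20 (not isolated), via tertiary carbinol 21 (not isolated)
Conditions: Mg, THF, 40 °C; then 19, −78 to 0 °C; then 1 M HCl, 0 °C
Reagents that add atoms: none
Why: Stork–Danheiser sequence on the four-membered vinylogous ester: 1,2-addition of 20 to the carbonyl gives 21, and acid hydrolysis of the enol ether with loss of ethanol transposes the carbonyl to give the 3-alkylcyclobutenone.

Step 9
Reactants: 22 3-(tridec-12-en-1-yl)cyclobut-2-en-1-one; 15 3-allyl-2,5-dimethoxyphenyl ethynyl ether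
Product: 27 3-(3-allyl-2,5-dimethoxyphenoxy)-5-(tridec-12-en-1-yl)phenol, via vinylketene 23 (not isolated), via vinylcyclobutenone 24 (not isolated), via dienylketene 25 (not isolated), via cyclohexadienone 26 (not isolated)
Conditions: 22 (1.3 equiv), toluene, 80 °C then 110 °C, argon; then KOH, MeOH, rt
Reagents that add atoms: none
Why: Danheiser benzannulation. At 80 °C cyclobutenone 22 opens by four-electron electrocyclic cleavage to vinylketene 23, whose ketene C=C adds [2+2] to the electron-rich triple bond of 15 and closes the transient four-membered ring of 24. Cyclobutenone 24 opens in turn to dienylketene 25, which closes ring A by a thermal disrotatory six-electron electrocyclisation (bond from the ketene carbon to the terminal methylene carbon) to dienone 26, and enolisation gives phenol 27. The closest known reactions are the same annulations of 3-alkylcyclobutenones with 1-alkoxy- and 1-siloxyalkynes; an aryloxyalkyne is a less donating member of that class, which is why an excess of 22 and the higher final temperature are planned. No stereocentre survives, since the sp3 carbon of 24 and the CH2 of 26 both end as aromatic CH. The selectivity needed is regiochemical: the oxygen-free alkyne carbon must bond to the ketene carbonyl carbon, and the oxygen lone pair of the ynol ether makes that terminal carbon the nucleophile, which places the aryloxy group meta to the new hydroxyl and the chain meta to both. The unactivated terminal alkenes do not add to a vinylketene at this temperature, and the aryl ynol ether cannot fragment by a retro-ene path. Any 27 that is O-acylated by a second molecule of 23 is returned to the phenol by the KOH/methanol treatment.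

Step 10
Reactants: 27 3-(3-allyl-2,5-dimethoxyphenoxy)-5-(tridec-12-en-1-yl)phenol
Product: 28 21-membered cyclophane alkene (ring B–CH2–CH=CH–(CH2)11–ring A, ring A free phenol, ring B 2,5-dimethoxy, E/Z mixture)
Conditions: second-generation Grubbs catalyst (H2IMes)(PCy3)Cl2Ru=CHPh (10 mol %), 1,4-benzoquinone (20 mol %), CH2Cl2 (1 mM), 40 °C
Reagents that add atoms: none
Why: Ring-closing metathesis of two terminal alkenes, driven by loss of ethylene; high dilution favours the 21-membered ring over oligomers, and benzoquinone intercepts ruthenium hydrides that would move the allyl double bond into conjugation.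

Step 11
Reactants: 28 21-membered cyclophane alkene (E/Z mixture)
Product: 29 saturated 21-membered cyclophane, ring B 2,5-dimethyl ether (the dimethyl ether of the target at the two ring B oxygens)
Conditions: H2 (1 atm), 10% Pd/C, EtOAc, rt
Reagents that add atoms: none
Why: Heterogeneous hydrogenation of a disubstituted alkene; both geometric isomers converge, and aryl methyl ethers, the diaryl ether and the phenol are inert.

Step 12
Reactants: 29 saturated 21-membered cyclophane, ring B 2,5-dimethyl ether
Product: 30 target macrocycle (ring A: 1-hydroxy, 3-aryloxy, 5-alkyl; ring B: 2,5-dihydroxy, 1-aryloxy, 3-alkyl; fourteen CH2 groups between the rings)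
Conditions: BBr3 (6 equiv), CH2Cl2, −78 °C to rt; aqueous work-up with Na2S2O4 under argon
Reagents that add atoms: none
Why: Lewis-acid demethylation of aryl methyl ethers by bromide attack at the methyl carbon; the diaryl ether has no sp3 carbon to attack and survives, and the reducing work-up keeps the hydroquinone from oxidising to the quinone.

## Compound list

1 | 2-bromo-4-methoxyphenol | COc1ccc(O)c(Br)c1 | starting material
2 | allyl bromide | C=CCBr | starting material
3 | 1-(allyloxy)-2-bromo-4-methoxybenzene | C=CCOc1ccc(OC)cc1Br | intermediate
4 | 6-allyl-2-bromo-4-methoxycyclohexa-2,4-dien-1-one (racemic, not isolated) | O=C1C(Br)=CC(OC)=CC1CC=C | intermediate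
5 | 2-allyl-6-bromo-4-methoxyphenol | Oc1c(Br)cc(OC)cc1CC=C | intermediate
6 | 1-allyl-3-bromo-2,5-dimethoxybenzene | COc1c(Br)cc(OC)cc1CC=C | intermediate
7 | (3-allyl-2,5-dimethoxyphenyl)lithium (not isolated) | [Li]c1cc(OC)cc(CC=C)c1OC | intermediate
8 | dimethyl (3-allyl-2,5-dimethoxyphenyl)boronate (not isolated) | COB(OC)c1cc(OC)cc(CC=C)c1OC | intermediate
9 | 3-allyl-2,5-dimethoxyphenol | Oc1cc(OC)cc(CC=C)c1OC | intermediate
10 | trichloroethylene | ClC=C(Cl)Cl | starting material
11 | dichloroacetylene (not isolated) | ClC#CCl | intermediate
12 | 1-allyl-3-{[(E)-1,2-dichlorovinyl]oxy}-2,5-dimethoxybenzene | Cl/C=C(/Cl)Oc1cc(OC)cc(CC=C)c1OC | intermediate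
13 | 1-allyl-3-[(chloroethynyl)oxy]-2,5-dimethoxybenzene (not isolated) | ClC#COc1cc(OC)cc(CC=C)c1OC | intermediate
14 | lithium 2-(3-allyl-2,5-dimethoxyphenoxy)ethynide (not isolated) | [Li]C#COc1cc(OC)cc(CC=C)c1OC | intermediate
15 | 3-allyl-2,5-dimethoxyphenyl ethynyl ether | C#COc1cc(OC)cc(CC=C)c1OC | intermediate
16 | 1,10-dibromodecane | BrCCCCCCCCCCBr | starting material
17 | allylmagnesium bromide | C=CC[Mg]Br | starting material
18 | 13-bromotridec-1-ene | C=CCCCCCCCCCCCBr | intermediate
19 | 3-ethoxycyclobut-2-enone | CCOC1=CC(=O)C1 | starting material
20 | tridec-12-en-1-ylmagnesium bromide (not isolated) | C=CCCCCCCCCCCC[Mg]Br | intermediate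
21 | 3-ethoxy-1-(tridec-12-en-1-yl)cyclobut-2-en-1-ol (racemic, formed as its bromomagnesium alkoxide, not isolated) | CCOC1=CC(O)(CCCCCCCCCCCC=C)C1 | intermediate
22 | 3-(tridec-12-en-1-yl)cyclobut-2-en-1-one | O=C1C=C(CCCCCCCCCCCC=C)C1 | intermediate
23 | 3-methylidenehexadeca-1,15-dien-1-one (vinylketene, not isolated) | O=C=CC(=C)CCCCCCCCCCCC=C | intermediate
24 | 3-(3-allyl-2,5-dimethoxyphenoxy)-4-(pentadeca-1,14-dien-2-yl)cyclobut-2-en-1-one (racemic, not isolated) | O=C1C=C(Oc2cc(OC)cc(CC=C)c2OC)C1C(=C)CCCCCCCCCCCC=C | intermediate
25 | (3E)-3-(3-allyl-2,5-dimethoxyphenoxy)-5-methylideneoctadeca-1,3,17-trien-1-one (dienylketene, ketene carbon and vinyl group cis, not isolated) | O=C=C/C(Oc1cc(OC)cc(CC=C)c1OC)=C\C(=C)CCCCCCCCCCCC=C | intermediate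
26 | 3-(3-allyl-2,5-dimethoxyphenoxy)-5-(tridec-12-en-1-yl)cyclohexa-2,4-dien-1-one (not isolated) | O=C1C=C(Oc2cc(OC)cc(CC=C)c2OC)C=C(CCCCCCCCCCCC=C)C1 | intermediate
27 | 3-(3-allyl-2,5-dimethoxyphenoxy)-5-(tridec-12-en-1-yl)phenol | Oc1cc(CCCCCCCCCCCC=C)cc(Oc2cc(OC)cc(CC=C)c2OC)c1 | intermediate
28 | 21-membered cyclophane alkene, ring B–CH2–CH=CH–(CH2)11–ring A, ring A phenol, ring B 2,5-dimethoxy (E/Z mixture) | Oc1cc2cc(c1)Oc1cc(OC)cc(c1OC)CC=CCCCCCCCCCCC2 | intermediate
29 | saturated 21-membered cyclophane, ring A phenol, ring B 2,5-dimethoxy | Oc1cc2cc(c1)Oc1cc(OC)cc(c1OC)CCCCCCCCCCCCCC2 | intermediate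
30 | CNP0393720.0, saturated 21-membered cyclophane, ring A phenol, ring B 2,5-dihydroxy | Oc1cc2cc(c1)Oc1cc(O)cc(c1O)CCCCCCCCCCCCCC2 | target

## Step count and risk

Total step count: 12. Longest linear sequence: 10 steps (steps 1 to 6, then 9 to 12). The cyclobutenone branch is 2 steps (7 and 8).

**Step 9 (key step).**
- What may go wrong: capture of vinylketene 23 by the aryloxyalkyne may be too slow. The aryl group takes electron density from the oxygen, so 15 is a weaker nucleophile than the alkoxy- and siloxyalkynes normally used. Dimerisation of the vinylketene and thermal oligomerisation of the terminal ynol ether could then consume both partners before ring A forms.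
- Fallback: it sets out from 18 and 9 and builds the diaryl ether by copper catalysis instead. The Grignard reagent 20 made from 18 would be coupled by a Kumada reaction (Pd(dppf)Cl2, THF) with an excess of 1,3-dibromo-5-(methoxymethoxy)benzene F1, itself made from 3,5-dibromophenol with chloromethyl methyl ether and i-Pr2NEt. This gives 1-bromo-3-(methoxymethoxy)-5-(tridec-12-en-1-yl)benzene F2. Ullmann ether synthesis of F2 with phenol 9 (CuI, N,N-dimethylglycine, Cs2CO3, dioxane, 90 °C) would give 1-(3-allyl-2,5-dimethoxyphenoxy)-3-(methoxymethoxy)-5-(tridec-12-en-1-yl)benzene F3. HCl in methanol would remove the acetal, and the route is rejoined at 27.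

**Step 6.**
- What may go wrong: loss of the terminal aryl ethynyl ether during quench and solvent exchange, by hydration to the aryl acetate or by oligomerisation on concentration.
- Fallback: it sets out from 12 and carries the alkyne in silyl-capped form. The lithium acetylide 14 would be trapped with chlorotrimethylsilane to give the storable 3-allyl-2,5-dimethoxyphenyl (trimethylsilyl)ethynyl ether F4. Benzannulation of F4 with 22 under the conditions of step 9 would give 3-(3-allyl-2,5-dimethoxyphenoxy)-5-(tridec-12-en-1-yl)-2-(trimethylsilyl)phenol F5. Protodesilylation at the doubly oxygen-activated ring carbon with trifluoroacetic acid in CH2Cl2 returns the route to 27.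

**Step 10.**
- What may go wrong: intermolecular metathesis to dimers and oligomers. A second risk is migration of the allyl double bond into conjugation with ring B before closure, which would lead to a ring with one carbon fewer.
- Fallback: it sets out from 27 and closes the same double bond reductively. Lemieux–Johnson cleavage of both terminal alkenes (OsO4 cat., NaIO4, 2,6-lutidine, dioxane/water) would give 12-[3-(2,5-dimethoxy-3-(2-oxoethyl)phenoxy)-5-hydroxyphenyl]dodecanal F6. Slow addition of F6 to low-valent titanium (TiCl3, Zn–Cu couple, DME, reflux) in a McMurry macrocyclisation would join the two aldehyde carbons and rejoin the route at 28.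

**Step 4.**
- What may go wrong: proton transfer from the doubly activated allylic/benzylic CH2 to the aryllithium, which would end in protodebromination in place of borylation.
- Fallback: it sets out from 6 and avoids the organolithium. Miyaura borylation (B2pin2, Pd(dppf)Cl2, KOAc, dioxane, 85 °C) would give 2-(3-allyl-2,5-dimethoxyphenyl)-4,4,5,5-tetramethyl-1,3,2-dioxaborolane F7. Oxidation of F7 with alkaline H2O2 returns the route to 9.

## Further compounds

F1 | step 9 | 1,3-dibromo-5-(methoxymethoxy)benzene | COCOc1cc(Br)cc(Br)c1
F2 | step 9 | 1-bromo-3-(methoxymethoxy)-5-(tridec-12-en-1-yl)benzene | COCOc1cc(Br)cc(CCCCCCCCCCCC=C)c1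
F3 | step 9 | 1-(3-allyl-2,5-dimethoxyphenoxy)-3-(methoxymethoxy)-5-(tridec-12-en-1-yl)benzene | COCOc1cc(CCCCCCCCCCCC=C)cc(Oc2cc(OC)cc(CC=C)c2OC)c1
F4 | step 6 | 3-allyl-2,5-dimethoxyphenyl (trimethylsilyl)ethynyl ether | C[Si](C)(C)C#COc1cc(OC)cc(CC=C)c1OC
F5 | step 6 | 3-(3-allyl-2,5-dimethoxyphenoxy)-5-(tridec-12-en-1-yl)-2-(trimethylsilyl)phenol | Oc1cc(CCCCCCCCCCCC=C)cc(Oc2cc(OC)cc(CC=C)c2OC)c1[Si](C)(C)C
F6 | step 10 | 12-[3-(2,5-dimethoxy-3-(2-oxoethyl)phenoxy)-5-hydroxyphenyl]dodecanal | Oc1cc(CCCCCCCCCCCC=O)cc(Oc2cc(OC)cc(CC=O)c2OC)c1
F7 | step 4 | 2-(3-allyl-2,5-dimethoxyphenyl)-4,4,5,5-tetramethyl-1,3,2-dioxaborolane | CC1(C)OB(OC1(C)C)c1cc(OC)cc(CC=C)c1OC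
A1 | alternative 1 | 19-membered macrocyclic aryl 1-alkylallyl ether (racemic), ring A methyl ether | COc1cc2cc(c1)Oc1cc(OC)ccc1OC(C=C)CCCCCCCCCCC2
A2 | alternative 1 | 21-membered cyclophane with free ring B C2 phenol and (E)-alkene | COc1cc2cc(c1)Oc1cc(OC)cc(c1O)C/C=C/CCCCCCCCCCC2
A3 | alternative 2 | pentacarbonyl[(E)-alkenyl(methoxy)carbene]chromium complex tethered to the ring A aryl ethynyl ether | COC(/C=C/CCCCCCCCCCCCCCc1cc(OC)cc(OC#C)c1)=[Cr](=C=O)(=C=O)(=C=O)(=C=O)=C=O
A4 | alternative 2 | macrocyclic diaryl ether with ring B as the 4-methoxyphenol | COc1cc2cc(c1)Oc1cc(OC)cc(c1O)CCCCCCCCCCCCCC2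
A5 | alternative 3 | 2-bromo-6-[14-(3-hydroxy-5-methoxyphenyl)tetradecyl]-1,4-benzoquinone | O=C1C=C(Br)C(=O)C(CCCCCCCCCCCCCCc2cc(O)cc(OC)c2)=C1
A6 | alternative 3 | macrocyclic 2-aryloxy-6-alkyl-1,4-benzoquinone | O=C1C=C2Oc3cc(OC)cc(c3)CCCCCCCCCCCCCCC(=C1)C2=O
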